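**Strategy.** In the flavanone half, the pyran oxygen O1 ties the C2 stereocentre to aromatic carbon C8a of ring A, so the heterocycle is disconnected at the O1–C8a aryl–oxygen bond. An (S)-benzylic carbinol, set by CBS reduction, is joined to a bromide at C8a by palladium-catalysed intramolecular etherification. This closes the pyran ring as a (2S)-flavan in one operation without ever breaking the C2–O bond. C4 stays a methylene during ring closure, so no base-labile β-aryloxy ketone is present, and it is oxidised afterwards. The cyclisation precursor is a 1-aryl-3-(2-bromoaryl)propan-1-ol that already carries the 5,7-di-O-benzylapigenin unit as the C6 diaryl ether.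

Key step: step 9

Assumption: the dihydro unit is numbered as a flavanone (O1, C2, C3, C4, C4a, C5–C8, C8a) and its C2 is (S) as read from the target SMILES; compound 14 is a C4-epimer mixture, drawn without C4 configuration because that centre becomes the carbonyl.

Step 1
Reactants: 1 2',4',6'-trihydroxyacetophenone
Product: 2 2'-hydroxy-4',6'-bis(benzyloxy)acetophenone
Conditions: BnBr (2.1 equiv), K2CO3, DMF, rt
Reagents that add atoms: benzyl bromide, BrCc1ccccc1
Why: Williamson etherification, in which the para and one ortho phenoxide are alkylated while the remaining ortho hydroxyl, hydrogen-bonded to the acetyl carbonyl, is the least nucleophilic and should stay free when two equivalents of halide are used.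

Step 2
Reactants: 2 2'-hydroxy-4',6'-bis(benzyloxy)acetophenone; 3 4-iodobenzaldehyde
Product: 4 (E)-2'-hydroxy-4',6'-bis(benzyloxy)-4-iodochalcone
Conditions: KOH (aq), EtOH/THF, rt
Reagents that add atoms: none
Why: Claisen–Schmidt aldol condensation of the methyl ketone enolate with a non-enolisable aldehyde, dehydration giving the conjugated (E)-enone while the aryl iodide and the benzyl ethers are inert to hydroxide at room temperature.

Step 3
Reactants: 4 (E)-2'-hydroxy-4',6'-bis(benzyloxy)-4-iodochalcone
Product: 5 5,7-bis(benzyloxy)-4'-iodoflavone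
Conditions: I2 (10 mol%), DMSO, 130 °C
Reagents that add atoms: none
Why: Iodine-catalysed oxidative cyclisation of a 2'-hydroxychalcone in DMSO, the standard flavone synthesis with DMSO as terminal oxidant, which should leave the aryl iodide and the benzyl ethers untouched.

Step 4
Reactants: 6 4-bromo-2,6-dimethoxyphenol
Product: 7 6-bromo-3-hydroxy-2,4-dimethoxybenzaldehyde
Conditions: Cl2CHOMe, TiCl4 (3 equiv), CH2Cl2, −10 °C → rt; then ice/H2O
Reagents that add atoms: dichloromethyl methyl ether, COC(Cl)Cl; water, O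
Why: Rieche formylation (electrophilic aromatic substitution, hydrolysed on work-up), for which the positions ortho and para to the hydroxyl are occupied and the two remaining ring CH groups are equivalent by symmetry, each ortho to one methoxy group and para to the other, so a single aldehyde should form.

Step 5
Reactants: 7 6-bromo-3-hydroxy-2,4-dimethoxybenzaldehyde; 8 4'-benzyloxyacetophenone
Product: 9 (E)-1-[4-(benzyloxy)phenyl]-3-(6-bromo-3-hydroxy-2,4-dimethoxyphenyl)prop-2-en-1-one
Conditions: KOH (aq), EtOH/THF, rt → 40 °C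
Reagents that add atoms: none
Why: Claisen–Schmidt aldol condensation with a non-enolisable aldehyde, in which the phenoxide formed is meta to the formyl group and so does not quench its electrophilicity, and dehydration gives the (E)-chalcone.

Step 6
Reactants: 9 (E)-1-[4-(benzyloxy)phenyl]-3-(6-bromo-3-hydroxy-2,4-dimethoxyphenyl)prop-2-en-1-one
Product: 10 1-[4-(benzyloxy)phenyl]-3-(6-bromo-3-hydroxy-2,4-dimethoxyphenyl)propan-1-one
Conditions: H2 (4 atm), RhCl(PPh3)3 (5 mol%), THF/EtOH, 40 °C
Reagents that add atoms: none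
Why: Homogeneous hydrogenation with Wilkinson's catalyst, which saturates the disubstituted enone C=C but, unlike heterogeneous palladium, should not cleave the aryl C–Br bond or the benzyl ether and does not reduce the ketone.

Step 7
Reactants: 10 1-[4-(benzyloxy)phenyl]-3-(6-bromo-3-hydroxy-2,4-dimethoxyphenyl)propan-1-one; 5 5,7-bis(benzyloxy)-4'-iodoflavone
Product: 11 1-[4-(benzyloxy)phenyl]-3-{6-bromo-2,4-dimethoxy-3-[4-(5,7-bis(benzyloxy)-4-oxo-4H-chromen-2-yl)phenoxy]phenyl}propan-1-one
Conditions: CuI (10 mol%), picolinic acid (20 mol%), K3PO4, DMSO, 80 °C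
Reagents that add atoms: none
Why: Ullmann-type copper-catalysed diaryl ether synthesis, in which the aryl iodide activated by the para chromone should add to Cu(I) much faster than the electron-rich, ortho-alkylated aryl bromide of 10, so the bromide is retained, and the picolinic acid system accepts phenols bearing two ortho substituents.

Step 8
Reactants: 11 1-[4-(benzyloxy)phenyl]-3-{6-bromo-2,4-dimethoxy-3-[4-(5,7-bis(benzyloxy)-4-oxo-4H-chromen-2-yl)phenoxy]phenyl}propan-1-one
Product: 12 (1S)-1-[4-(benzyloxy)phenyl]-3-{6-bromo-2,4-dimethoxy-3-[4-(5,7-bis(benzyloxy)-4-oxo-4H-chromen-2-yl)phenoxy]phenyl}propan-1-ol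
Conditions: (R)-Me-CBS (20 mol%), BH3·SMe2, THF, −20 °C; then MeOH
Reagents that add atoms: none
Why: Corey–Bakshi–Shibata reduction, in which the (R)-oxazaborolidine–borane complex binds the aryl ketone with the aryl group as the large substituent and delivers hydride to the Re face, setting the (S)-carbinol, while the far less electrophilic pyranone carbonyl of the flavone should not be reduced at low temperature.

Step 9
Reactants: 12 (1S)-1-[4-(benzyloxy)phenyl]-3-{6-bromo-2,4-dimethoxy-3-[4-(5,7-bis(benzyloxy)-4-oxo-4H-chromen-2-yl)phenoxy]phenyl}propan-1-ol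
Product: 13 (2S)-4'-benzyloxy-5,7-dimethoxy-6-[4-(5,7-bis(benzyloxy)-4-oxo-4H-chromen-2-yl)phenoxy]flavan
Conditions: Pd(OAc)2 (5 mol%), 2-(di-tert-butylphosphino)-1,1'-binaphthyl (6 mol%), Cs2CO3, toluene, 80 °C
Reagents that add atoms: none
Why: Pd(0) formed from Pd(OAc)2 and the bulky phosphine inserts into the C8a–Br bond, carbonate-assisted binding of the carbinol gives an aryl(alkoxo)palladium(II) species, and C–O reductive elimination releases the flavan and Pd(0). The closest known reaction type is the palladium-catalysed intramolecular etherification of aryl halides with secondary alcohols (Buchwald-type C–O coupling), which gives chromans and flavans. The six-membered pyran ring closes by reductive elimination from a seven-membered oxapalladacycle, formally a 6-exo closure onto C8a. No new stereocentre is made: the C2–O bond is never broken, so the (S)-carbinol becomes (2S) with retention, the descriptor staying the same because the priority order O > aryl > CH2 > H persists. The selectivity needed is reductive elimination over β-hydride elimination of the palladium alkoxide, which the hindered electron-rich monophosphine secures, and the substrate offers a single C–halogen bond. Because C4 is a methylene there is no enolisable β-aryloxy ketone, so the carbonate base cannot open the ring through a chalcone and racemise C2.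

Step 10
Reactants: 13 (2S)-4'-benzyloxy-5,7-dimethoxy-6-[4-(5,7-bis(benzyloxy)-4-oxo-4H-chromen-2-yl)phenoxy]flavan
Product: 14 (2S,4RS)-4'-benzyloxy-5,7-dimethoxy-6-[4-(5,7-bis(benzyloxy)-4-oxo-4H-chromen-2-yl)phenoxy]flavan-4-ol
Conditions: DDQ (1.3 equiv), CH2Cl2/pH 7 buffer (10:1), 0 °C → rt; crude product used directly
Reagents that add atoms: water, O
Why: DDQ benzylic oxidation by hydride abstraction, an oxygenation established at C4 of 5,7-dialkoxyflavans, in which the C4 cation is stabilised by O1 and the 5-methoxy group (ortho) and the 7-methoxy group (para) of ring A far better than a cation at C2 would be, and is captured by water to give the 4-ol as an inconsequential C4-epimer mixture with C2 untouched.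

Step 11
Reactants: 14 (2S,4RS)-4'-benzyloxy-5,7-dimethoxy-6-[4-(5,7-bis(benzyloxy)-4-oxo-4H-chromen-2-yl)phenoxy]flavan-4-ol
Product: 15 (2S)-4'-benzyloxy-5,7-dimethoxy-6-[4-(5,7-bis(benzyloxy)-4-oxo-4H-chromen-2-yl)phenoxy]flavanone
Conditions: Dess–Martin periodinane, pyridine, CH2Cl2, 0 °C → rt
Reagents that add atoms: none
Why: Dess–Martin oxidation of a secondary benzylic alcohol under buffered, essentially neutral conditions, so both C4 epimers should converge on the ketone without ionisation at C4 and without base-induced ring opening (retro-oxa-Michael) that would racemise C2.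

Step 12
Reactants: 15 (2S)-4'-benzyloxy-5,7-dimethoxy-6-[4-(5,7-bis(benzyloxy)-4-oxo-4H-chromen-2-yl)phenoxy]flavanone
Product: 16 (2S)-5,4'-dihydroxy-7-methoxy-6-[4-(5,7-dihydroxy-4-oxo-4H-chromen-2-yl)phenoxy]flavanone (target)
Conditions: BCl3 (excess), C6HMe5, CH2Cl2, −78 → 0 °C; then MeOH/H2O
Reagents that add atoms: none
Why: Lewis-acid ether cleavage, in which BCl3 with pentamethylbenzene as a non-basic benzyl-cation scavenger removes the three aryl benzyl ethers at low temperature and, on warming, the boron chelate between the C4 carbonyl and the peri 5-methoxy group directs selective demethylation there, leaving the non-chelated 7-methoxy group and the diaryl ether intact under acidic conditions that should not epimerise C2.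

**Compound list**

1 | 2',4',6'-trihydroxyacetophenone | CC(=O)c1c(O)cc(O)cc1O | starting material
2 | 2'-hydroxy-4',6'-bis(benzyloxy)acetophenone | CC(=O)c1c(O)cc(OCc2ccccc2)cc1OCc1ccccc1 | intermediate
3 | 4-iodobenzaldehyde | O=Cc1ccc(I)cc1 | starting material
4 | (E)-2'-hydroxy-4',6'-bis(benzyloxy)-4-iodochalcone | O=C(/C=C/c1ccc(I)cc1)c1c(O)cc(OCc2ccccc2)cc1OCc1ccccc1 | intermediate
5 | 5,7-bis(benzyloxy)-4'-iodoflavone | Ic1ccc(-c2cc(=O)c3c(OCc4ccccc4)cc(OCc4ccccc4)cc3o2)cc1 | intermediate
6 | 4-bromo-2,6-dimethoxyphenol | COc1cc(Br)cc(OC)c1O | starting material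
7 | 6-bromo-3-hydroxy-2,4-dimethoxybenzaldehyde | COc1cc(Br)c(C=O)c(OC)c1O | intermediate
8 | 4'-benzyloxyacetophenone | CC(=O)c1ccc(OCc2ccccc2)cc1 | starting material
9 | (E)-1-[4-(benzyloxy)phenyl]-3-(6-bromo-3-hydroxy-2,4-dimethoxyphenyl)prop-2-en-1-one | COc1cc(Br)c(/C=C/C(=O)c2ccc(OCc3ccccc3)cc2)c(OC)c1O | intermediate
10 | 1-[4-(benzyloxy)phenyl]-3-(6-bromo-3-hydroxy-2,4-dimethoxyphenyl)propan-1-one | COc1cc(Br)c(CCC(=O)c2ccc(OCc3ccccc3)cc2)c(OC)c1O | intermediate
11 | 1-[4-(benzyloxy)phenyl]-3-{6-bromo-2,4-dimethoxy-3-[4-(5,7-bis(benzyloxy)-4-oxo-4H-chromen-2-yl)phenoxy]phenyl}propan-1-one | COc1cc(Br)c(c(OC)c1Oc1ccc(-c2cc(=O)c3c(OCc4ccccc4)cc(OCc4ccccc4)cc3o2)cc1)CCC(=O)c1ccc(OCc2ccccc2)cc1 | intermediate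
12 | (1S)-1-[4-(benzyloxy)phenyl]-3-{6-bromo-2,4-dimethoxy-3-[4-(5,7-bis(benzyloxy)-4-oxo-4H-chromen-2-yl)phenoxy]phenyl}propan-1-ol | COc1cc(Br)c(c(OC)c1Oc1ccc(-c2cc(=O)c3c(OCc4ccccc4)cc(OCc4ccccc4)cc3o2)cc1)CC[C@H](O)c1ccc(OCc2ccccc2)cc1 | intermediate
13 | (2S)-4'-benzyloxy-5,7-dimethoxy-6-[4-(5,7-bis(benzyloxy)-4-oxo-4H-chromen-2-yl)phenoxy]flavan | COc1cc2c(c(OC)c1Oc1ccc(-c3cc(=O)c4c(OCc5ccccc5)cc(OCc5ccccc5)cc4o3)cc1)CC[C@@H](c1ccc(OCc3ccccc3)cc1)O2 | intermediate
14 | (2S,4RS)-4'-benzyloxy-5,7-dimethoxy-6-[4-(5,7-bis(benzyloxy)-4-oxo-4H-chromen-2-yl)phenoxy]flavan-4-ol | COc1cc2c(c(OC)c1Oc1ccc(-c3cc(=O)c4c(OCc5ccccc5)cc(OCc5ccccc5)cc4o3)cc1)C(O)C[C@@H](c1ccc(OCc3ccccc3)cc1)O2 | intermediate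
15 | (2S)-4'-benzyloxy-5,7-dimethoxy-6-[4-(5,7-bis(benzyloxy)-4-oxo-4H-chromen-2-yl)phenoxy]flavanone | COc1cc2c(c(OC)c1Oc1ccc(-c3cc(=O)c4c(OCc5ccccc5)cc(OCc5ccccc5)cc4o3)cc1)C(=O)C[C@@H](c1ccc(OCc3ccccc3)cc1)O2 | intermediate
16 | (2S)-5,4'-dihydroxy-7-methoxy-6-[4-(5,7-dihydroxy-4-oxo-4H-chromen-2-yl)phenoxy]flavanone | COc1cc2c(c(O)c1Oc1ccc(-c3cc(=O)c4c(O)cc(O)cc4o3)cc1)C(=O)C[C@@H](c1ccc(O)cc1)O2 | target

**Totals**

Total step count: 12. Longest linear sequence: 9 steps (steps 4–12 from 6; the flavone branch, steps 1–3 and then 7–12, is equally long).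

**Steps most likely to fail**

Step 9 (palladium etherification). β-Hydride elimination from the palladium alkoxide may outrun C–O reductive elimination, giving the ketone and a hydrodebrominated arene, or oxidative addition into the electron-rich C8a–Br bond may stall. The fallback forms the other pyran C–O bond (O1–C2) by Mitsunobu displacement with inversion. It sets out from ketone 11. Reduction with the (S)-Me-CBS catalyst and BH3·SMe2 should give the (1R)-carbinol F1. Miyaura borylation (B2pin2, PdCl2(dppf), KOAc, dioxane, 90 °C) converts the bromide into the aryl pinacol boronate F2. Oxidation with NaBO3·4H2O in THF/H2O gives the ring-A phenol F3. Mitsunobu cyclisation (PPh3, DIAD, toluene, 0 °C) closes the pyran ring with inversion at the carbinol carbon and comes back to the route at flavan 13.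

Step 10 (DDQ oxidation at C4). The C4 cation may lose a C3 proton to give the flav-3-ene, which is oxidised further to the flavylium ion with loss of the C2 stereocentre, or hydride may be abstracted at C2. The fallback replaces aqueous capture by anhydrous benzylic acetoxylation, which gives an isolable ester and keeps the acid-labile free carbinol out of the oxidising medium. It sets out from flavan 13. DDQ in CH2Cl2/AcOH at 0 °C should give the (2S,4RS)-4-acetoxyflavan F4. Treatment with LiOH in THF/H2O at 0 °C, where acyl cleavage and solvolysis converge, gives the 4-ol and comes back to the route at 14.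

Step 7 (Ullmann etherification). Copper may insert competitively into the C–Br bond of 10, causing oligomeric ethers or loss of the bromide, or the doubly ortho-substituted phenoxide may couple sluggishly. The fallback makes the diaryl ether by SNAr and builds the flavone afterwards. It sets out from chalcone 9. Heating with 4-fluorobenzaldehyde and K2CO3 in DMF at 110 °C should give the 4-aryloxybenzaldehyde chalcone F5. Claisen–Schmidt condensation with acetophenone 2 (KOH, EtOH/THF) gives the bis-chalcone F6. I2 (cat.) in DMSO at 130 °C cyclises only the 2'-hydroxychalcone half to the flavone–chalcone F7. Hydrogenation with RhCl(PPh3)3 then saturates the remaining disubstituted enone and comes back to the route at 11.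

**Further compounds**

F1 | step 9 | (1R)-1-[4-(benzyloxy)phenyl]-3-{6-bromo-2,4-dimethoxy-3-[4-(5,7-bis(benzyloxy)-4-oxo-4H-chromen-2-yl)phenoxy]phenyl}propan-1-ol | COc1cc(Br)c(c(OC)c1Oc1ccc(-c2cc(=O)c3c(OCc4ccccc4)cc(OCc4ccccc4)cc3o2)cc1)CC[C@@H](O)c1ccc(OCc2ccccc2)cc1
F2 | step 9 | pinacol boronate of F1 (Bpin in place of Br) | COc1cc(B2OC(C)(C)C(C)(C)O2)c(c(OC)c1Oc1ccc(-c2cc(=O)c3c(OCc4ccccc4)cc(OCc4ccccc4)cc3o2)cc1)CC[C@@H](O)c1ccc(OCc2ccccc2)cc1
F3 | step 9 | (1R)-1-[4-(benzyloxy)phenyl]-3-{6-hydroxy-2,4-dimethoxy-3-[4-(5,7-bis(benzyloxy)-4-oxo-4H-chromen-2-yl)phenoxy]phenyl}propan-1-ol | COc1cc(O)c(c(OC)c1Oc1ccc(-c2cc(=O)c3c(OCc4ccccc4)cc(OCc4ccccc4)cc3o2)cc1)CC[C@@H](O)c1ccc(OCc2ccccc2)cc1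
F4 | step 10 | (2S,4RS)-4-acetoxy-4'-benzyloxy-5,7-dimethoxy-6-[4-(5,7-bis(benzyloxy)-4-oxo-4H-chromen-2-yl)phenoxy]flavan | COc1cc2c(c(OC)c1Oc1ccc(-c3cc(=O)c4c(OCc5ccccc5)cc(OCc5ccccc5)cc4o3)cc1)C(OC(C)=O)C[C@@H](c1ccc(OCc3ccccc3)cc1)O2
F5 | step 7 | 4-{6-[(E)-3-(4-benzyloxyphenyl)-3-oxoprop-1-enyl]-5-bromo-2,6... (3-bromo-2-chalconyl-4,6... see SMILES) 4-(aryloxy)benzaldehyde chalcone from 9 | COc1cc(Br)c(/C=C/C(=O)c2ccc(OCc3ccccc3)cc2)c(OC)c1Oc1ccc(C=O)cc1
F6 | step 7 | bis-chalcone from F5 and 2 | COc1cc(Br)c(/C=C/C(=O)c2ccc(OCc3ccccc3)cc2)c(OC)c1Oc1ccc(/C=C/C(=O)c2c(O)cc(OCc3ccccc3)cc2OCc2ccccc2)cc1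
F7 | step 7 | (E)-chalcone analogue of 11 (flavone–chalcone) | COc1cc(Br)c(/C=C/C(=O)c2ccc(OCc3ccccc3)cc2)c(OC)c1Oc1ccc(-c2cc(=O)c3c(OCc4ccccc4)cc(OCc4ccccc4)cc3o2)cc1
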